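At early times, before any target has formed, the uncatalysed step with partner is the one step that can run, and each target it makes opens the other two.

| flask | substrate | partner | temperature | time |
|---|---|---|---|---|
| birch | 0.050 M | 0.250 M | 100 °C | 2.5 min |
| maple | 0.050 M | 0.250 M | 80 °C | 2.5 min |
| oak | 0.050 M | 0.250 M | 120 °C | 2.5 min |

    substrate + partner + target → 2 target (k1 = 2.76 L² mol⁻² s⁻¹, Ea1 = 42.0 kJ mol⁻¹)
    substrate + target → side product (k2 = 0.0865 L mol⁻¹ s⁻¹, Ea2 = 58.0 kJ mol⁻¹)
    substrate + partner → target (k3 = 0.00159 L mol⁻¹ s⁻¹, Ea3 = 71.0 kJ mol⁻¹)
    (constants at 100 °C)

- in percentages every species weighs as the substrate in it: one side product counts as two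
- at 100 °C the constants are as listed, elsewhere as the activation energies make them

- the flask that comes out highest in amount of target, in percent of the substrate charged, or "all alike" when all lie within 1.5 percentage points (birch / maple / oak / all alike)
- target at the end, in percent of the substrate charged, birch
- target at the end, in percent of the substrate charged, maple
- target at the end, in percent of the substrate charged, oak

Once target is present, two steps compete for it. Write k_m for the constant of the step that uses substrate, partner and target, which gains one target net (autocatalysis), and k_l for the step to side product, which loses one. Both rates carry substrate and target, so these cancel in the quotient S = k_m[partner]/k_l, the making-to-losing ratio, a selectivity factor. Its zero point is S = 1, where target is made as fast as it is lost. I hold partner at its charge, though the run consumes some, and I set the uncatalysed step aside here, though it supplies the first target.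

Of every S + 1 substrates consumed, S make a target and one destroys a target. So the target gained per substrate consumed is Y = (S − 1)/(S + 1).

In birch, S is 7.98 and Y is 77.7%. The loss step has the higher activation energy, by 16.0 kJ mol⁻¹, so heat lowers S. Maple has 10.7 and Y of 82.9%. Oak has 6.14 and Y of 72.0%.

But Y counts per substrate consumed, and you also need the clock. Early on, with substrate near its charge, each target present adds (k_m[partner] − k_l)[substrate] target per unit time, which is S − 1 times k_l[substrate]. That makes a doubling time of 0.795 min in maple, 0.383 min in birch and 0.201 min in oak. Set against the 2.5 min allowed, those times come to 3.14 doublings for maple and 12.4 for oak, a count that stops holding once substrate falls away from its charge. I therefore expect maple low, birch partway, and oak highest, close to its Y.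

The forecast gives oak highest, with birch 41%, maple 4.8% and oak 68%, and says of the cap that heat puts on oak: “that costs far less than the shortfall in conversion at the lower temperatures”.

The simulation gives oak highest: birch 45.8%, maple 5.51%, oak 71.2%. Oak has converted 99.0% of its substrate at the end. Oak's Y times that conversion is 71.3%, level with the target found there, though Y held partner at its charge and oak ends with 83.0% of it.

Now take a repeat of birch at 125 °C. There S is 5.77, so Y is 70.5%, lower than oak's. The flask gives 70.5% of target, with 0.26% of its substrate left.

The numbers come from no measurement, and the outcome is calculated.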